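Retrosynthetic overview
1. Enabling feature: in the 1,2-dioxane ring (O1, O2, C3, C4, C5, C6), the CH2 of the acetic acid arm on C3 and the CH2 of the ethyl group on quaternary C6 lie on the same ring face, as does the C4 ethyl. These two carbons can therefore be joined as the CH=CH bridge of a 2,3-dioxabicyclo[2.2.2]oct-5-ene.
2. Endgame: acid ⇒ primary alcohol; C6 ethyl ⇒ C6 vinyl (diimide); C3 CH2CH2OH ⇒ C3 vinyl (hindered borane); 3,6-divinyl dioxane ⇒ bicyclic endoperoxide + ethene (ring-opening metathesis).
3. Key disconnection: endoperoxide ⇒ singlet oxygen + (R)-5-ethyl-1-alkenylcyclohexa-1,3-diene. The C3–O2 and C6–O1 bonds form together, and the C4 ethyl group relays its configuration to C3 and C6.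
4. Triene ⇒ through-conjugated dienyl triflate of (S)-5-ethylcyclohex-2-enone (organocatalytic Michael/aldol/decarboxylation of pent-2-enal and tert-butyl acetoacetate) + E-alkenylzinc from methylalumination of (S)-4-ethyloct-1-yne (Evans ethylation of a hexanoyl imide).
5. Ring order: the carbocycle (ring A) is made first, the dioxane (ring B) second by bridging ring A with O–O, and ring A is then cut open at its remaining C=C.
Key step: step 9

Assumption: all monocyclic peroxides are numbered O1, O2, C3 (arm), C4 (ethyl), C5, C6 (quaternary), even where lowest-locant rules would run the other way, and both enantiomers of the diarylprolinol silyl ether catalyst are taken as commercial.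

Step 1
Reactants: 1 (S)-4-benzyl-1,3-oxazolidin-2-one; 2 hexanoyl chloride
Product: 3 (S)-4-benzyl-3-hexanoyl-1,3-oxazolidin-2-one
Conditions: Et3N, 4-(dimethylamino)pyridine (cat.), CH2Cl2, 0 °C to rt
Reagents that add atoms: none
Why: Nucleophile-catalysed N-acylation of the oxazolidinone with an acid chloride is a routine way to load the auxiliary and leaves its stereocentre untouched.

Step 2
Reactants: 3 (S)-4-benzyl-3-hexanoyl-1,3-oxazolidin-2-one; 4 ethyl iodide
Product: 6 (4S)-4-benzyl-3-[(2S)-2-ethylhexanoyl]-1,3-oxazolidin-2-one, via sodium Z-enolate 5 (not isolated)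
Conditions: NaN(SiMe3)2, THF, −78 °C; EtI (5 equiv), −78 to −20 °C
Reagents that add atoms: ethyl iodide 4, CCI
Why: In this Evans asymmetric alkylation the chelated sodium Z-enolate is ethylated on the face away from the benzyl group, which sets the 2S centre (the future side-chain stereocentre), and a large excess of the unactivated iodide makes up for its low reactivity.

Step 3
Reactants: 6 (4S)-4-benzyl-3-[(2S)-2-ethylhexanoyl]-1,3-oxazolidin-2-one
Product: 7 (S)-2-ethylhexan-1-ol
Conditions: LiBH4, H2O (1 equiv), Et2O, 0 °C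
Reagents that add atoms: none
Why: Borohydride reduction of the exocyclic imide carbonyl releases the primary alcohol without epimerisation and returns the auxiliary.

Step 4
Reactants: 7 (S)-2-ethylhexan-1-ol
Product: 8 (S)-3-(iodomethyl)heptane
Conditions: I2, PPh3, imidazole, CH2Cl2, 0 °C to rt
Reagents that add atoms: iodine, II
Why: Appel-type iodination (oxyphosphonium activation, then SN2 at the primary carbon) does not touch the neighbouring stereocentre.

Step 5
Reactants: 8 (S)-3-(iodomethyl)heptane; 9 lithium acetylide ethylenediamine complex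
Product: 10 (S)-4-ethyloct-1-yne
Conditions: DMSO, 0 °C to rt
Reagents that add atoms: lithium acetylide (as complex 9), [Li]C#C
Why: SN2 alkynylation of a primary iodide by lithium acetylide in a dipolar aprotic solvent gives the terminal alkyne directly, and the β-branch slows the substitution without blocking it.

Step 6
Reactants: 11 (E)-pent-2-enal; 12 tert-butyl 3-oxobutanoate
Product: 15 (S)-5-ethylcyclohex-2-en-1-one, via Michael adduct 13 (not isolated), via cyclic keto ester 14 (not isolated)
Conditions: (R)-2-{bis[3,5-bis(trifluoromethyl)phenyl](trimethylsilyloxy)methyl}pyrrolidine (10 mol %), neat, rt; then TsOH·H2O (20 mol %), toluene, 80 °C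
Reagents that add atoms: none
Why: Iminium-catalysed asymmetric Michael addition followed by acid-promoted intramolecular aldol condensation, tert-butyl ester cleavage and decarboxylation is a known one-pot entry to 5-alkylcyclohex-2-enones; the diaryl(silyloxy)methyl group of the R catalyst blocks one face of the E-iminium ion, so the keto ester adds to the Si face of C3 of the enal and sets the S centre (future C4), and the enone C=C forms on the side remote from the ethyl group, which a desaturation of 3-ethylcyclohexanone would not guarantee.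

Step 7
Reactants: 15 (S)-5-ethylcyclohex-2-en-1-one
Product: 16 (R)-5-ethylcyclohexa-1,3-dien-1-yl trifluoromethanesulfonate
Conditions: Tf2O, 2,6-di-tert-butyl-4-methylpyridine, CH2Cl2, 0 °C to rt
Reagents that add atoms: trifluoromethanesulfonic anhydride, O=S(=O)(OS(=O)(=O)C(F)(F)F)C(F)(F)F
Why: In this thermodynamic dienyl triflate formation from an enone, O-triflation gives a triflyloxyallyl cation with most of its charge at C3, so the hindered pyridine removes a C4 proton and the through-conjugated 1-triflyloxy-1,3-diene forms rather than the cross-conjugated isomer, while the C5 centre is untouched (its descriptor becomes R only through a change of priorities).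

Step 8
Reactants: 10 (S)-4-ethyloct-1-yne; 17 trimethylaluminium; 16 (R)-5-ethylcyclohexa-1,3-dien-1-yl trifluoromethanesulfonate
Product: 20 (5R)-5-ethyl-1-[(1E,4S)-4-ethyl-2-methyloct-1-en-1-yl]cyclohexa-1,3-diene, via alkenylalane 18 (not isolated), via alkenylzinc bromide 19 (not isolated)
Conditions: 10, Me3Al (2 equiv), Cp2ZrCl2 (20 mol %), CH2Cl2, 0 °C to rt; volatiles off in vacuo; ZnBr2, THF, 0 °C; 16, Pd(PPh3)4 (5 mol %), THF, rt
Reagents that add atoms: trimethylaluminium 17, C[Al](C)C (ZnBr2 leaves atoms only in 19)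
Why: Zirconium-catalysed syn methylalumination of the terminal alkyne fixes the E trisubstituted alkene, and Negishi coupling of the derived alkenylzinc with the dienyl triflate under zerovalent palladium catalysis proceeds with retention at both sp2 carbons.

Step 9
Reactants: 20 (5R)-5-ethyl-1-[(1E,4S)-4-ethyl-2-methyloct-1-en-1-yl]cyclohexa-1,3-diene; 21 oxygen
Product: 22 (1R,4S,8R)-8-ethyl-1-[(1E,4S)-4-ethyl-2-methyloct-1-en-1-yl]-2,3-dioxabicyclo[2.2.2]oct-5-ene (ethyl syn to the C5=C6 bridge)
Conditions: O2, 5,10,15,20-tetraphenylporphyrin (1 mol %), visible light (LED), CH2Cl2, −78 °C, stopped when 20 is consumed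
Reagents that add atoms: oxygen 21, O=O
Why: Sensitised singlet oxygen adds suprafacially, in a concerted if asynchronous [4+2] cycloaddition, across C1 and C4 of the s-cis-locked ring diene of 20 and makes the C6–O1 and C3–O2 bonds (dioxane numbering) in one event; the closest known reaction is the photooxygenation of alkylated cyclohexa-1,3-dienes to 2,3-dioxabicyclo[2.2.2]oct-5-enes (α-terpinene to ascaridole type). Ring B (O1–O2–C3–C4–C5–C6) is closed by this intermolecular cycloaddition, with the O–O unit bridging the 1,4-positions of ring A, so no separate cyclisation is needed. C3 and C6 are the new stereocentres: their mutual cis relation follows from the suprafacial addition, and their absolute sense comes from the C4 ethyl group, which sits next to one reacting terminus and in its pseudoaxial conformer covers one diene face, so oxygen bonds on the other face and the ethyl group ends up syn to the etheno bridge. Face selectivity is the least well secured demand, because singlet oxygen is small and the pseudoequatorial conformer shields little; hence the low temperature and the planned chromatographic removal of the syn adduct. Site selectivity is secured by the substrate: the semicyclic diene reaches an s-cis geometry only by pressing the methyl group that is cis to the ring against ring C2–H, and the ene reaction of the trisubstituted alkene is slower than cycloaddition to an electron-rich cisoid diene.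

Step 10
Reactants: 22 (1R,4S,8R)-8-ethyl-1-[(1E,4S)-4-ethyl-2-methyloct-1-en-1-yl]-2,3-dioxabicyclo[2.2.2]oct-5-ene; 23 ethene
Product: 24 (3R,4R,6R)-3,6-diethenyl-4-ethyl-6-[(1E,4S)-4-ethyl-2-methyloct-1-en-1-yl]-1,2-dioxane (all-cis vinyl/ethyl/vinyl)
Conditions: ethene (1–3 bar), second-generation Hoveyda–Grubbs catalyst RuCl2(H2IMes)(=CH-C6H4-2-OiPr) (H2IMes = 1,3-dimesitylimidazolidin-2-ylidene, 5–10 mol %), CH2Cl2, rt, dark; ethyl vinyl ether quench
Reagents that add atoms: ethene 23, C=C
Why: Proposed new method: ring-opening metathesis with ethene has not been shown on bicyclic endoperoxides; the ruthenium methylidene should add [2+2] to the strained cis alkene from the face flanked by the O–O bridge (the other face carries the syn ethyl group), cycloreversion releases the strain of the bicyclo[2.2.2] frame and lets the boat dioxane relax to a chair, and ethene caps the new alkylidene, while the trisubstituted alkene next to the quaternary carbon is inert to metathesis, a phosphine-free catalyst leaves no phosphine to attack O–O, and no stereocentre is touched; the closest known reactions are the ethenolysis and ring-opening cross-metathesis of bicyclo[2.2.2]octenes and of 2-oxa-3-azabicyclo[2.2.2]oct-5-enes, and cross-metathesis on alkenes that carry dialkyl peroxide rings.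

Step 11
Reactants: 24 (3R,4R,6R)-3,6-diethenyl-4-ethyl-6-[(1E,4S)-4-ethyl-2-methyloct-1-en-1-yl]-1,2-dioxane
Product: 26 2-{(3R,4R,6R)-6-ethenyl-4-ethyl-6-[(1E,4S)-4-ethyl-2-methyloct-1-en-1-yl]-1,2-dioxan-3-yl}ethan-1-ol, via trialkylborane 25 (not isolated)
Conditions: (Me2CHCHMe)2BH (from BH3·THF and 2-methylbut-2-ene, 1.1 equiv), THF, 0 °C; NaBO3·4H2O, THF/H2O, rt
Reagents that add atoms: sodium perborate, [Na+].[Na+].O[B-]1(O)OO[B-](O)(O)OO1 (disiamylborane, CC(C)C(C)BC(C)C(C)C, leaves atoms only in 25)
Why: In this hydroboration–oxidation with a hindered dialkylborane, disiamylborane places boron on the terminal carbon of the vinyl group at tertiary C3 much faster than on the vinyl group at fully substituted C6 and ignores the trisubstituted alkene, dialkyl peroxides are known to survive hydroboration, and the mildly basic perborate avoids Kornblum–DeLaMare cleavage at C3–H.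

Step 12
Reactants: 26 2-{(3R,4R,6R)-6-ethenyl-4-ethyl-6-[(1E,4S)-4-ethyl-2-methyloct-1-en-1-yl]-1,2-dioxan-3-yl}ethan-1-ol
Product: 27 2-{(3R,4R,6S)-4,6-diethyl-6-[(1E,4S)-4-ethyl-2-methyloct-1-en-1-yl]-1,2-dioxan-3-yl}ethan-1-ol
Conditions: KO2CN=NCO2K, AcOH, MeOH/CH2Cl2, 0 °C to rt
Reagents that add atoms: none
Why: Diimide reduction, the standard way to saturate alkenes beside a peroxide, transfers hydrogen concertedly to the monosubstituted vinyl group far faster than to the trisubstituted alkene and does not cleave O–O, and C6 keeps its geometry (its descriptor becomes S only through a change of priorities).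

Step 13
Reactants: 27 2-{(3R,4R,6S)-4,6-diethyl-6-[(1E,4S)-4-ethyl-2-methyloct-1-en-1-yl]-1,2-dioxan-3-yl}ethan-1-ol
Product: 29 2-{(3R,4R,6S)-4,6-diethyl-6-[(1E,4S)-4-ethyl-2-methyloct-1-en-1-yl]-1,2-dioxan-3-yl}acetic acid (target), via aldehyde 28 (not isolated)
Conditions: 2,2,6,6-tetramethylpiperidin-1-oxyl (TEMPO, 20 mol %), PhI(OAc)2 (2.5 equiv), MeCN/H2O, rt
Reagents that add atoms: water, O
Why: Oxoammonium oxidation (TEMPO/PhI(OAc)2) of the primary alcohol through the aldehyde hydrate to the acid runs in weakly acidic aqueous medium, so neither β-elimination of the peroxide from 28 nor attack on the alkene or on O–O is expected.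

Compound list
1 | (S)-4-benzyl-1,3-oxazolidin-2-one | O=C1N[C@@H](Cc2ccccc2)CO1 | starting material
2 | hexanoyl chloride | CCCCCC(Cl)=O | starting material
3 | (S)-4-benzyl-3-hexanoyl-1,3-oxazolidin-2-one | CCCCCC(=O)N1[C@@H](Cc2ccccc2)COC1=O | intermediate
4 | ethyl iodide | CCI | starting material
5 | sodium Z-enolate of 3 | [Na+].[O-]/C(=C\CCCC)N1[C@@H](Cc2ccccc2)COC1=O | intermediate
6 | (4S)-4-benzyl-3-[(2S)-2-ethylhexanoyl]-1,3-oxazolidin-2-one | CCCC[C@H](CC)C(=O)N1[C@@H](Cc2ccccc2)COC1=O | intermediate
7 | (S)-2-ethylhexan-1-ol | CCCC[C@H](CC)CO | intermediate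
8 | (S)-3-(iodomethyl)heptane | CCCC[C@H](CC)CI | intermediate
9 | lithium acetylide ethylenediamine complex | [Li]C#C.NCCN | starting material
10 | (S)-4-ethyloct-1-yne | CCCC[C@H](CC)CC#C | intermediate
11 | (E)-pent-2-enal | CC/C=C/C=O | starting material
12 | tert-butyl 3-oxobutanoate | CC(=O)CC(=O)OC(C)(C)C | starting material
13 | tert-butyl (3S)-2-acetyl-3-ethyl-5-oxopentanoate (C2 epimers) | O=CC[C@H](CC)C(C(C)=O)C(=O)OC(C)(C)C | intermediate
14 | tert-butyl (6S)-6-ethyl-2-oxocyclohex-3-ene-1-carboxylate (C1 epimers) | O=C1C=CC[C@H](CC)C1C(=O)OC(C)(C)C | intermediate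
15 | (S)-5-ethylcyclohex-2-en-1-one | O=C1C=CC[C@H](CC)C1 | intermediate
16 | (R)-5-ethylcyclohexa-1,3-dien-1-yl trifluoromethanesulfonate | O=S(=O)(OC1=CC=C[C@H](CC)C1)C(F)(F)F | intermediate
17 | trimethylaluminium | C[Al](C)C | starting material
18 | [(1E,4S)-4-ethyl-2-methyloct-1-en-1-yl]dimethylalane | CCCC[C@H](CC)C/C(C)=C/[Al](C)C | intermediate
19 | [(1E,4S)-4-ethyl-2-methyloct-1-en-1-yl]zinc bromide | CCCC[C@H](CC)C/C(C)=C/[Zn]Br | intermediate
20 | (5R)-5-ethyl-1-[(1E,4S)-4-ethyl-2-methyloct-1-en-1-yl]cyclohexa-1,3-diene | CCCC[C@H](CC)C/C(C)=C/C1=CC=C[C@H](CC)C1 | intermediate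
21 | oxygen (photosensitised to the singlet state) | O=O | starting material
22 | (1R,4S,8R)-8-ethyl-1-[(1E,4S)-4-ethyl-2-methyloct-1-en-1-yl]-2,3-dioxabicyclo[2.2.2]oct-5-ene, ethyl syn to the etheno bridge | CCCC[C@H](CC)C/C(C)=C/[C@]1(C=C2)C[C@@H](CC)[C@@H]2OO1 | intermediate
23 | ethene | C=C | starting material
24 | (3R,4R,6R)-3,6-diethenyl-4-ethyl-6-[(1E,4S)-4-ethyl-2-methyloct-1-en-1-yl]-1,2-dioxane | CCCC[C@H](CC)C/C(C)=C/[C@]1(C=C)C[C@@H](CC)[C@@H](C=C)OO1 | intermediate
25 | bis(3-methylbutan-2-yl)borane adduct of the C3 vinyl group of 24 | CCCC[C@H](CC)C/C(C)=C/[C@]1(C=C)C[C@@H](CC)[C@@H](CCB(C(C)C(C)C)C(C)C(C)C)OO1 | intermediate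
26 | 2-{(3R,4R,6R)-6-ethenyl-4-ethyl-6-[(1E,4S)-4-ethyl-2-methyloct-1-en-1-yl]-1,2-dioxan-3-yl}ethan-1-ol | CCCC[C@H](CC)C/C(C)=C/[C@]1(C=C)C[C@@H](CC)[C@@H](CCO)OO1 | intermediate
27 | 2-{(3R,4R,6S)-4,6-diethyl-6-[(1E,4S)-4-ethyl-2-methyloct-1-en-1-yl]-1,2-dioxan-3-yl}ethan-1-ol | CCCC[C@H](CC)C/C(C)=C/[C@]1(CC)C[C@@H](CC)[C@@H](CCO)OO1 | intermediate
28 | 2-{(3R,4R,6S)-4,6-diethyl-6-[(1E,4S)-4-ethyl-2-methyloct-1-en-1-yl]-1,2-dioxan-3-yl}acetaldehyde | CCCC[C@H](CC)C/C(C)=C/[C@]1(CC)C[C@@H](CC)[C@@H](CC=O)OO1 | intermediate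
29 | 2-{(3R,4R,6S)-4,6-diethyl-6-[(1E,4S)-4-ethyl-2-methyloct-1-en-1-yl]-1,2-dioxan-3-yl}acetic acid | CCCC[C@H](CC)C/C(C)=C/[C@]1(CC)C[C@@H](CC)[C@@H](CC(=O)O)OO1 | target

Total step count: 13. Longest linear sequence: 11 (steps 1–5, then 8–13).

Steps most likely to fail

1. Step 10 (ring-opening metathesis of the endoperoxide).
- Risk: the ruthenium carbene may be consumed by electron transfer to, or insertion into, the O–O bond, with rearrangement of the endoperoxide. The bridge alkene may also be too shielded by the quaternary bridgehead and the syn ethyl group to react.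
- Fallback: it uses known chemistry and cleaves the bridge with ozone before the side-chain alkene exists. It sets out from 16 and 8 and comes back at 24.
- Sonogashira coupling of 16 with propyne (PdCl2(PPh3)2, CuI, Et3N) should give (R)-5-ethyl-1-(prop-1-yn-1-yl)cyclohexa-1,3-diene F1.
- Photooxygenation as in step 9 should give the alkynyl endoperoxide F2.
- Ozonolysis of the etheno bridge is a known reaction of 2,3-dioxabicyclo[2.2.2]oct-5-enes, and an alkyne survives it. With Me2S work-up it should give the cis-1,2-dioxane-3,6-dicarbaldehyde F3.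
- Double Wittig methylenation (Ph3P=CH2, THF, −78 °C) leads to the divinyl alkynyl dioxane F4.
- Hydrostannation under zerovalent palladium catalysis (Bu3SnH, Pd(PPh3)4) adds syn and places tin on the methyl-bearing alkyne carbon, away from the quaternary centre. This gives the E-alkenylstannane F5.
- Iodine converts F5 with retention into the E-alkenyl iodide F6.
- Negishi coupling of F6 with (S)-(2-ethylhexyl)zinc iodide F7 (from 8, Zn, LiCl, THF) under PdCl2(dppf) delivers 24.

2. Step 9 (key step).
- Risk: facial selectivity may be poor, because the ethyl group is small and can sit pseudoequatorial. Ene oxygenation of the side-chain alkene on over-irradiation adds to the loss.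
- Fallback: the approach changes from relying on kinetic face control to separation and recycling. It sets out from 20 (as its unwanted cycloadduct) and comes back at 20.
- The syn-face endoperoxide F8 is separated from 22 and reduced with thiourea in MeOH to the cis-ene-1,4-diol F9.
- Reductive 1,4-elimination of this 2-ene-1,4-diol with low-valent titanium (TiCl3, LiAlH4, THF) regenerates triene 20, with its C5 centre and E alkene intact, for another pass through step 9.

3. Step 11 (selective hydroboration).
- Risk: the borane may not discriminate enough between the two vinyl groups, and B–H may slowly reduce the O–O bond.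
- Fallback: the differentiation is moved to cross-metathesis, where a vinyl group on a quaternary carbon is very reluctant. It sets out from 24 and comes back at 26.
- Cross-metathesis of 24 with 4,4,5,5-tetramethyl-2-vinyl-1,3,2-dioxaborolane, using the catalyst of step 10, should engage only the C3 vinyl group and give the E-alkenylboronate F10.
- Perborate oxidation of the C–B bond gives the vinyl-bearing dioxanyl acetaldehyde F11.
- NaBH4 in MeOH at 0 °C reduces F11 to 26.

Further compounds
F1 | step 10 | (R)-5-ethyl-1-(prop-1-yn-1-yl)cyclohexa-1,3-diene | CC#CC1=CC=C[C@H](CC)C1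
F2 | step 10 | (1R,4S,8R)-8-ethyl-1-(prop-1-yn-1-yl)-2,3-dioxabicyclo[2.2.2]oct-5-ene | CC#C[C@]1(C=C2)C[C@@H](CC)[C@@H]2OO1
F3 | step 10 | (3S,4R,6S)-4-ethyl-6-(prop-1-yn-1-yl)-1,2-dioxane-3,6-dicarbaldehyde | CC#C[C@]1(C=O)C[C@@H](CC)[C@@H](C=O)OO1
F4 | step 10 | (3R,4R,6R)-3,6-diethenyl-4-ethyl-6-(prop-1-yn-1-yl)-1,2-dioxane | CC#C[C@]1(C=C)C[C@@H](CC)[C@@H](C=C)OO1
F5 | step 10 | (3R,4R,6R)-3,6-diethenyl-4-ethyl-6-[(E)-2-(tributylstannyl)prop-1-en-1-yl]-1,2-dioxane | CCCC[Sn](CCCC)(CCCC)/C(C)=C/[C@]1(C=C)C[C@@H](CC)[C@@H](C=C)OO1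
F6 | step 10 | (3R,4R,6R)-3,6-diethenyl-4-ethyl-6-[(E)-2-iodoprop-1-en-1-yl]-1,2-dioxane | I/C(C)=C/[C@]1(C=C)C[C@@H](CC)[C@@H](C=C)OO1
F7 | step 10 | (S)-(2-ethylhexyl)zinc iodide | CCCC[C@H](CC)C[Zn]I
F8 | step 9 | (1S,4R,8R)-8-ethyl-1-[(1E,4S)-4-ethyl-2-methyloct-1-en-1-yl]-2,3-dioxabicyclo[2.2.2]oct-5-ene, ethyl syn to the peroxide bridge | CCCC[C@H](CC)C/C(C)=C/[C@@]1(C=C2)C[C@@H](CC)[C@H]2OO1
F9 | step 9 | 5-ethyl-1-[(1E,4S)-4-ethyl-2-methyloct-1-en-1-yl]cyclohex-2-ene-1,4-diol, both hydroxyl groups cis to the ethyl group | CCCC[C@H](CC)C/C(C)=C/[C@@]1(O)C=C[C@H](O)[C@H](CC)C1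
F10 | step 11 | pinacol (E)-2-{(3S,4R,6R)-6-ethenyl-4-ethyl-6-[(1E,4S)-4-ethyl-2-methyloct-1-en-1-yl]-1,2-dioxan-3-yl}ethenylboronate | CCCC[C@H](CC)C/C(C)=C/[C@]1(C=C)C[C@@H](CC)[C@@H](/C=C/B2OC(C)(C)C(C)(C)O2)OO1
F11 | step 11 | 2-{(3R,4R,6R)-6-ethenyl-4-ethyl-6-[(1E,4S)-4-ethyl-2-methyloct-1-en-1-yl]-1,2-dioxan-3-yl}acetaldehyde | CCCC[C@H](CC)C/C(C)=C/[C@]1(C=C)C[C@@H](CC)[C@@H](CC=O)OO1
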